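The β-triketone unit of the target (C5=O, C7–OH, C6 isobutyryl) is carried as a 3-isopropylisoxazole fused across C5–C6, a temporary ring opened last by N–O reduction and hydrolysis.
Key disconnections: the ring-fusion bond C4a–C8a at the quaternary stereocentre and the pyran olefin C3=C4, both made in one phosphine-triggered cascade that closes the carbocycle and the 2H-pyran together.
Enabling feature: C4a is the γ-carbon of the C7 ketone through C5=C6 and the neighbour of C4; C8a is the β-carbon of the C7 enone and carries the pyran oxygen (an addition–elimination site); the C3=C4 olefin lies between two fully substituted carbons (C2 and C4a), so a C4 ylide and a C3 aldehyde cannot enolise. One phosphorus on C4 therefore triggers the C–C bond, controls C4a and is spent in the olefination.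
Precursor assembly: symmetric diprenylated diketone → isoxazole → C4 methylene on the lateral carbon (Mannich/elimination) → C8a with the O–CMe2–CHO arm and a MeS leaving group (thio-Claisen with a xanthate, S-methylation).
Ring order: isoxazole (step 2) → carbocycle and 2H-pyran together (step 9) → isoxazole opened to the acyl enol (steps 10 and 11).

Key step: step 9

Assumptions: locants are the chromene locants of the target (O1, C2, C3, C4, C4a, C5 to C8, C8a); the target is one enol tautomer of a β-triketone and is reached as the equilibrating tautomer set; the sense of induction of the phospholane in step 9 cannot be predicted, so the enantiomer that leads to 4aR is assigned by the first run (both are commercial).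

Step 1
Reactants: 1 pentane-2,4-dione; 2 1-bromo-3-methylbut-2-ene (2 equiv)
Product: 4 2,12-dimethyltrideca-2,11-diene-6,8-dione, via 8-methylnon-7-ene-2,4-dione 3 (not isolated)
Conditions: LiN(i-Pr)2 (2.1 equiv), THF, −78 → 0 °C; 2 (1.0 equiv); then LiN(i-Pr)2 (1.05 equiv), −78 → 0 °C; 2 (1.0 equiv); aq NH4Cl
Reagents that add atoms: none
Why: β-diketone dianion γ-alkylation run twice in one flask; the terminal carbanion is the most nucleophilic site, the remaining methyl is deprotonated in preference to the substituted methylene, and the bromide is displaced without allylic transposition.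

Step 2
Reactants: 4 2,12-dimethyltrideca-2,11-diene-6,8-dione; 5 2-methylpropanal oxime
Product: 8 1-[3-isopropyl-5-(4-methylpent-3-en-1-yl)isoxazol-4-yl]-5-methylhex-4-en-1-one, via hydroximoyl chloride 6 (not isolated), via nitrile oxide 7 (not isolated)
Conditions: 5, N-chlorosuccinimide, DMF, 23 °C; then 4, Et3N, EtOH, 0 → 23 °C
Reagents that add atoms: none
Why: 1,3-diketone/nitrile oxide isoxazole synthesis (enolate carbon adds to the nitrile oxide, the oxime oxygen condenses with a flanking carbonyl); the symmetry of 4 removes any regiochemical question and makes the isobutyryl carbon isoxazole C3.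

Step 3
Reactants: 8 1-[3-isopropyl-5-(4-methylpent-3-en-1-yl)isoxazol-4-yl]-5-methylhex-4-en-1-one
Product: 9 1-{5-[1-(dimethylamino)-5-methylhex-4-en-2-yl]-3-isopropylisoxazol-4-yl}-5-methylhex-4-en-1-one (racemic)
Conditions: LiN(i-Pr)2 (2.2 equiv), THF, −78 °C; Me2N=CH2 I (Eschenmoser's salt, 1.0 equiv), −78 → −20 °C; aq NaHCO3
Reagents that add atoms: N,N-dimethylmethyleneiminium iodide (Eschenmoser's salt), C=[N+](C)C.[I-]
Why: the first equivalent of base forms the ketone enolate (masking C8) and the second removes a lateral proton of the isoxazole 5-alkyl group, and the less stabilised lateral carbanion of the dianion should attack the iminium ion (lateral metalation of a 5-alkylisoxazole, dianion rule, Mannich reaction); the new stereocentre is destroyed in step 4.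

Step 4
Reactants: 9 Mannich base
Product: 11 1-[3-isopropyl-5-(5-methylhexa-1,4-dien-2-yl)isoxazol-4-yl]-5-methylhex-4-en-1-one, via trimethylammonium iodide 10 (not isolated)
Conditions: MeI, MeCN, 23 °C; then K2CO3, MeCN–H2O, 40 °C
Reagents that add atoms: none
Why: N-methylation and E1cB (Hofmann-type) elimination of trimethylamine, helped by the acidity of the lateral proton (vinylogous to the 4-acyl group), should give the 1,1-disubstituted olefin whose CH2 is the future C4.

Step 5
Reactants: 12 1,1-dimethoxypropan-2-one
Product: 13 1,1-dimethoxy-2-methylpropan-2-ol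
Conditions: MeMgBr, THF, 0 °C; aq NH4Cl
Reagents that add atoms: methylmagnesium bromide, C[Mg]Br
Why: Grignard addition to the ketone of a protected α-keto aldehyde gives the tertiary alcohol that becomes O1–C2(Me2)–C3.

Step 6
Reactants: 13 1,1-dimethoxy-2-methylpropan-2-ol
Product: 15 O-(1,1-dimethoxy-2-methylpropan-2-yl) S-methyl carbonodithioate, via sodium xanthate 14 (not isolated)
Conditions: NaH, THF, 0 °C; CS2; then MeI, 0 °C; used at once
Reagents that add atoms: carbon disulfide, S=C=S; iodomethane, CI
Why: xanthate ester formation (first stage of a Chugaev sequence); the tertiary xanthate is kept cold and used directly to avoid thermal elimination.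

Step 7
Reactants: 11 vinyl isoxazole ketone; 15 xanthate ester
Product: 17 2-{[(1,1-dimethoxy-2-methylpropan-2-yl)oxy](methylsulfanyl)methylidene}-1-[3-isopropyl-5-(5-methylhexa-1,4-dien-2-yl)isoxazol-4-yl]-5-methylhex-4-en-1-one (E/Z mixture), via thionoester 16 (not isolated)
Conditions: LiN(SiMe3)2 (2.2 equiv), THF, −78 °C; 15, −78 → −40 °C; then MeI (2.5 equiv), −40 → 0 °C
Reagents that add atoms: iodomethane, CI
Why: Claisen-type thioacylation, in which the kinetic ketone enolate adds to C=S of 15 and methanethiolate (a better leaving group than the tertiary alkoxide) is expelled, followed by S-methylation of the enethiolate of 16 to the α-oxo ketene O,S-acetal; both olefin isomers present the same C8a.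

Step 8
Reactants: 17 ketene O,S-acetal dimethyl acetal
Product: 18 2-{[2-{[3-isopropyl-5-(5-methylhexa-1,4-dien-2-yl)isoxazol-4-yl]carbonyl}-5-methyl-1-(methylsulfanyl)hexa-1,4-dien-1-yl]oxy}-2-methylpropanal (E/Z mixture)
Conditions: LiBF4, MeCN–H2O (98:2), 40 °C
Reagents that add atoms: water, O
Why: mild Lewis-acid acetal hydrolysis should unmask the non-enolisable C3 aldehyde, the push–pull ketene acetal and the isoxazole being inert under these conditions.

Step 9
Reactants: 18 aldehyde
Product: 21 (4aR)-2,2-dimethyl-4a,8-bis(3-methylbut-2-en-1-yl)-2H-chromen-7(4aH)-one fused at C5–C6 to a 3-isopropylisoxazole (isoxazole O on C5), via phosphonium tetrafluoroborate 19 (not isolated), via cyclised phosphonium tetrafluoroborate 20 (not isolated)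
Conditions: trans-2,5-dimethyl-1-phenylphospholane·HBF4 (1.05 equiv, the enantiomer that delivers 4aR), MeCN, 40 °C; then KOt-Bu (2.2 equiv), THF, −40 → 23 °C, same flask
Reagents that add atoms: none
Why: Proposed new method: the phospholanium salt delivers its phosphine to C4, the terminal vinyl carbon and δ-position of the C7 ketone through the isoxazole C4–C5 bond (acid-mediated hydrophosphination as with vinyl ketones and vinylpyridines), to give 19; KOt-Bu then removes the C4a proton, the carbanion adds to C8a of the α-oxo ketene O,S-acetal and expels methanethiolate to give 20, and the C4 ylide of 20 olefinates the C3 aldehyde, the closest known reaction types being the phosphine-triggered intramolecular Rauhut–Currier reaction, Michael/intramolecular Wittig annulations of vinylphosphonium salts and carbanion additions to α-oxo ketene dithioacetals. The carbocycle closes by a 6-endo-trig addition–elimination (C4a onto C8a, C8=C8a kept in the ring) and the 2H-pyran by a 6-exo-trig ylide addition with oxaphosphetane collapse, which can only give the cis ring olefin. C4a is set in the C–C bond-forming step under reagent control by the C2-symmetric phospholanium group on the adjacent C4, the element that differentiates the enolate faces in enantioselective Rauhut–Currier cyclisations, and (4aR) is the configuration aimed at. Because C4a becomes quaternary the phosphine cannot leave by β-elimination (the normal catalytic turnover), so it is spent as the Wittig phosphorus, and complete prior conversion to 19 leaves no free vinyl group for the released thiolate. The selectivities required are carbon over oxygen attack, six-membered over other ring sizes and the C4 ylide over ylides on the phospholane ring: the isoxazole masks the C5 and acyl oxygens, leaves C4a–H as the only acidic proton and holds the two arms ortho, the C7 oxygen could only form a four-membered ring and the C3 aldehyde a nine-membered one with C4a, and ylides equilibrate by proton transfer while only the C4 ylide has the aldehyde within reach.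

Step 10
Reactants: 21 tricyclic isoxazole
Product: 22 (4aR)-6-(1-amino-2-methylpropylidene)-2,2-dimethyl-4a,8-bis(3-methylbut-2-en-1-yl)-2H-chromene-5,7(4aH,6H)-dione
Conditions: Mo(CO)6, MeCN–H2O, 80 °C
Reagents that add atoms: none
Why: reductive N–O cleavage of a 4-acylisoxazole to the 2-(aminoalkylidene)-1,3-dione (standard isoxazole unmasking) should leave the olefins and the quaternary C4a untouched.

Step 11
Reactants: 22 enaminone
Product: 23 (4aR)-7-hydroxy-2,2-dimethyl-4a,8-bis(3-methylbut-2-en-1-yl)-6-(2-methylpropanoyl)-2H-chromen-5(4aH)-one (CNP0119032.1)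
Conditions: NaOH (2 equiv), EtOH–H2O, 50 °C; then 1 M HCl to pH 4, 0 °C
Reagents that add atoms: water, O
Why: enaminone hydrolysis (hydroxide adds to the aminoalkylidene carbon, ammonia is lost) should free the β-triketone, which settles on acidification as the hydrogen-bonded enol drawn; C4a is quaternary and cannot epimerise.

Compound list
1 | pentane-2,4-dione | CC(=O)CC(=O)C | starting material
2 | 1-bromo-3-methylbut-2-ene (prenyl bromide) | CC(C)=CCBr | starting material
3 | 8-methylnon-7-ene-2,4-dione | CC(=O)CC(=O)CCC=C(C)C | intermediate (not isolated)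
4 | 2,12-dimethyltrideca-2,11-diene-6,8-dione | CC(C)=CCCC(=O)CC(=O)CCC=C(C)C | intermediate
5 | 2-methylpropanal oxime | CC(C)C=NO | starting material
6 | N-hydroxy-2-methylpropanimidoyl chloride | CC(C)C(Cl)=NO | intermediate (not isolated)
7 | 2-methylpropanenitrile oxide | CC(C)C#[N+][O-] | intermediate (not isolated)
8 | 1-[3-isopropyl-5-(4-methylpent-3-en-1-yl)isoxazol-4-yl]-5-methylhex-4-en-1-one | CC(C)c1noc(CCC=C(C)C)c1C(=O)CCC=C(C)C | intermediate
9 | 1-{5-[1-(dimethylamino)-5-methylhex-4-en-2-yl]-3-isopropylisoxazol-4-yl}-5-methylhex-4-en-1-one (racemic) | CC(C)c1noc(C(CN(C)C)CC=C(C)C)c1C(=O)CCC=C(C)C | intermediate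
10 | trimethylammonium iodide of 9 | CC(C)c1noc(C(C[N+](C)(C)C)CC=C(C)C)c1C(=O)CCC=C(C)C.[I-] | intermediate (not isolated)
11 | 1-[3-isopropyl-5-(5-methylhexa-1,4-dien-2-yl)isoxazol-4-yl]-5-methylhex-4-en-1-one | CC(C)c1noc(C(=C)CC=C(C)C)c1C(=O)CCC=C(C)C | intermediate
12 | 1,1-dimethoxypropan-2-one | CC(=O)C(OC)OC | starting material
13 | 1,1-dimethoxy-2-methylpropan-2-ol | COC(OC)C(C)(C)O | intermediate
14 | sodium O-(1,1-dimethoxy-2-methylpropan-2-yl) carbonodithioate | COC(OC)C(C)(C)OC(=S)[S-].[Na+] | intermediate (not isolated)
15 | O-(1,1-dimethoxy-2-methylpropan-2-yl) S-methyl carbonodithioate | COC(OC)C(C)(C)OC(=S)SC | intermediate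
16 | thionoester: O-(1,1-dimethoxy-2-methylpropan-2-yl) 2-{[3-isopropyl-5-(5-methylhexa-1,4-dien-2-yl)isoxazol-4-yl]carbonyl}-5-methylhex-4-enethioate | CC(C)c1noc(C(=C)CC=C(C)C)c1C(=O)C(CC=C(C)C)C(=S)OC(C)(C)C(OC)OC | intermediate (not isolated)
17 | ketene O,S-acetal (dimethyl acetal), E/Z mixture | CC(C)c1noc(C(=C)CC=C(C)C)c1C(=O)C(CC=C(C)C)=C(SC)OC(C)(C)C(OC)OC | intermediate
18 | ketene O,S-acetal aldehyde, E/Z mixture (key-step precursor) | CC(C)c1noc(C(=C)CC=C(C)C)c1C(=O)C(CC=C(C)C)=C(SC)OC(C)(C)C=O | intermediate
19 | phosphonium tetrafluoroborate (phospholanium on C4, C4a–H, epimer mixture at C4a; configuration of the trans-phospholane not encoded in the SMILES of 19 and 20) | CC(C)c1noc(C(CC=C(C)C)C[P+]2(c3ccccc3)C(C)CCC2C)c1C(=O)C(CC=C(C)C)=C(SC)OC(C)(C)C=O.F[B-](F)(F)F | intermediate (not isolated)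
20 | cyclised phosphonium tetrafluoroborate (C4a–C8a formed, R at the quaternary carbon, C3 aldehyde free) | CC(C)c1noc2c1C(=O)C(CC=C(C)C)=C(OC(C)(C)C=O)[C@@]2(CC=C(C)C)C[P+]1(c2ccccc2)C(C)CCC1C.F[B-](F)(F)F | intermediate (not isolated)
21 | (4aR)-tricyclic isoxazole: 2,2-dimethyl-4a,8-bis(3-methylbut-2-en-1-yl)-2H-chromen-7(4aH)-one fused at C5–C6 to a 3-isopropylisoxazole (isoxazole O on C5, isoxazole C4 = C6) | CC(C)c1noc2c1C(=O)C(CC=C(C)C)=C1OC(C)(C)C=C[C@]12CC=C(C)C | intermediate
22 | (4aR)-6-(1-amino-2-methylpropylidene)-2,2-dimethyl-4a,8-bis(3-methylbut-2-en-1-yl)-2H-chromene-5,7(4aH,6H)-dione | CC(C)C(N)=C1C(=O)C(CC=C(C)C)=C2OC(C)(C)C=C[C@@]2(CC=C(C)C)C1=O | intermediate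
23 | (4aR)-7-hydroxy-2,2-dimethyl-4a,8-bis(3-methylbut-2-en-1-yl)-6-(2-methylpropanoyl)-2H-chromen-5(4aH)-one (CNP0119032.1) | CC(C)=CCC1=C2OC(C)(C)C=C[C@@]2(CC=C(C)C)C(=O)C(C(=O)C(C)C)=C1O | target

Total step count: 11. Longest linear sequence: 9 steps (1–4, 7–11); steps 5 and 6 prepare xanthate 15.

Steps most likely to fail

Step 9 (Proposed new method). The cascade may stall because phosphine loss from the deprotonated salt outruns the hindered C4a–C8a ring closure, after which the released thiolate can add to C4. It may also close with low facial selectivity at C4a, or form the ylide on the phospholane ring. Fallback with known reactions, setting out from 8 and returning to 21: the dianion of 8 is trapped at the lateral carbon with acetaldehyde to give 1-[5-(2-hydroxy-6-methylhept-5-en-3-yl)-3-isopropylisoxazol-4-yl]-5-methylhex-4-en-1-one F1. This is dehydrated through its methanesulfonate F2 (MeSO2Cl, Et3N; then DBU) to the 5-(6-methylhepta-2,5-dien-3-yl)isoxazole F3. Thioacylation with 15 as in step 7, through thionoester F4, and S-methylation give ketene O,S-acetal F5. γ-Deprotonation of the propenyl methyl group under asymmetric phase-transfer catalysis (N-(9-anthracenylmethyl)cinchoninium or -cinchonidinium chloride, whichever delivers 7R, CsOH·H2O, PhMe, −20 °C) and α-selective vinylic substitution at C8a should give the (7R)-7-ethenyl-1,2-benzisoxazol-4(7H)-one F6; enantioselective phase-transfer vinylic substitution and vinylogous isoxazole alkylation are known reaction types. Acetal hydrolysis (LiBF4, wet MeCN) gives aldehyde F7, Wittig methylenation (Ph3P=CH2) gives diene F8, and ring-closing metathesis with the Hoveyda–Grubbs second-generation catalyst forms C3=C4 and gives 21.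

Step 3. Site selectivity may be lost (aminomethylation at the ketone α-carbon, or double alkylation) if the second deprotonation is incomplete. Fallback setting out from 8 and returning to 9: the ketone is first blocked as its trimethylsilyl enol ether F9 (LiN(i-Pr)2, Me3SiCl, −78 °C). The lateral position alone is then lithiated (n-BuLi, −78 °C) and aminomethylated with Eschenmoser's salt to give the silylated Mannich base F10, and aqueous fluoride work-up removes the silyl group to give 9.

Step 7. The tertiary xanthate may eliminate thermally before it is attacked, or the enolate may add to the neighbouring vinyl group before thioacylation. Fallback setting out from 11 and returning to 17: the order of C–S and C–O bond formation is reversed. The enolate of 11 is treated with CS2 and then MeI (2 equiv) to give the α-oxo ketene dithioacetal F11 (standard ketene dithioacetal synthesis). One methylsulfanyl group is then displaced by the potassium alkoxide of 13 (KH, 18-crown-6, THF, 0 °C; addition–elimination) to give 17.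

Further compounds
F1 | step 9 | 1-[5-(2-hydroxy-6-methylhept-5-en-3-yl)-3-isopropylisoxazol-4-yl]-5-methylhex-4-en-1-one | CC(C)c1noc(C(C(C)O)CC=C(C)C)c1C(=O)CCC=C(C)C
F2 | step 9 | methanesulfonate of F1 | CC(C)c1noc(C(C(C)OS(C)(=O)=O)CC=C(C)C)c1C(=O)CCC=C(C)C
F3 | step 9 | 1-[3-isopropyl-5-(6-methylhepta-2,5-dien-3-yl)isoxazol-4-yl]-5-methylhex-4-en-1-one | CC(C)c1noc(C(=CC)CC=C(C)C)c1C(=O)CCC=C(C)C
F4 | step 9 | thionoester from F3 and 15 | CC(C)c1noc(C(=CC)CC=C(C)C)c1C(=O)C(CC=C(C)C)C(=S)OC(C)(C)C(OC)OC
F5 | step 9 | ketene O,S-acetal from F4 (E/Z mixture) | CC(C)c1noc(C(=CC)CC=C(C)C)c1C(=O)C(CC=C(C)C)=C(SC)OC(C)(C)C(OC)OC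
F6 | step 9 | (7R)-6-[(1,1-dimethoxy-2-methylpropan-2-yl)oxy]-7-ethenyl-3-isopropyl-5,7-bis(3-methylbut-2-en-1-yl)-1,2-benzisoxazol-4(7H)-one | CC(C)c1noc2c1C(=O)C(CC=C(C)C)=C(OC(C)(C)C(OC)OC)[C@]2(C=C)CC=C(C)C
F7 | step 9 | 2-{[(7R)-7-ethenyl-3-isopropyl-5,7-bis(3-methylbut-2-en-1-yl)-4-oxo-4,7-dihydro-1,2-benzisoxazol-6-yl]oxy}-2-methylpropanal | CC(C)c1noc2c1C(=O)C(CC=C(C)C)=C(OC(C)(C)C=O)[C@]2(C=C)CC=C(C)C
F8 | step 9 | (7R)-7-ethenyl-3-isopropyl-6-[(2-methylbut-3-en-2-yl)oxy]-5,7-bis(3-methylbut-2-en-1-yl)-1,2-benzisoxazol-4(7H)-one | CC(C)c1noc2c1C(=O)C(CC=C(C)C)=C(OC(C)(C)C=C)[C@]2(C=C)CC=C(C)C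
F9 | step 3 | trimethylsilyl enol ether of 8 | CC(C)c1noc(CCC=C(C)C)c1C(O[Si](C)(C)C)=CCC=C(C)C
F10 | step 3 | trimethylsilyl enol ether of 9 | CC(C)c1noc(C(CN(C)C)CC=C(C)C)c1C(O[Si](C)(C)C)=CCC=C(C)C
F11 | step 7 | 2-[bis(methylsulfanyl)methylidene]-1-[3-isopropyl-5-(5-methylhexa-1,4-dien-2-yl)isoxazol-4-yl]-5-methylhex-4-en-1-one | CC(C)c1noc(C(=C)CC=C(C)C)c1C(=O)C(CC=C(C)C)=C(SC)SC
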